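**Retrosynthetic overview**
1. There is one strategic disconnection: the acyl C–O bond between the caffeoyl carbonyl and the tertiary O-1. It leads back to (−)-quinic acid and caffeic acid, both used unprotected.
2. O-1 is reached through its geminal carboxyl group. The caffeoyl group is first placed on CO2H as a mixed anhydride, then moved to O-1 by a 1,4-O→O acyl shift.
3. The acyl donor is the bench-stable N-succinimidyl ester of caffeic acid. Catalytic imidazole carries the acyl group from it to the carboxyl group.
4. No ring is built. The arene and the cyclohexane are bought in, and the only ring formed is a transient spiro-1,3-dioxolan-4-one that opens again in the same flask.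
5. All four stereocentres come from quinic acid. No bond to C1, C3, C4 or C5 is broken, and the E-alkene is carried through.

Assumption: IUPAC quinic acid numbering is used. The SMILES decodes to the 1-O-ester of natural (−)-quinic acid: 1-O, 3-OH and 4-OH lie on one ring face, CO2H and 5-OH on the other, C3 and C5 are both R, and the alkene is E.

**Step 1**
Reactants: 1 caffeic acid, (E)-3-(3,4-dihydroxyphenyl)prop-2-enoic acid
Product: 3 N-succinimidyl (E)-caffeate, via O-caffeoyl-N,N'-dicyclohexylisourea 2 (not isolated)
Conditions: NHS (1.2 equiv), DCC (1.05 equiv), THF, Ar, 0 °C → rt, 16 h; filter, recrystallise (EtOAc/hexane)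
Reagents that add atoms: N-hydroxysuccinimide, O=C1CCC(=O)N1O
Why: This is a DMAP-free carbodiimide active-ester formation (Steglich-type activation) in which the acidic, α-effect N–OH of NHS captures 2 much faster than the neutral catechol OH groups do, so no phenol protection is needed, no stereocentre is formed and the E-alkene is untouched.

**Step 2**
Reactants: 3 N-succinimidyl (E)-caffeate; 4 (−)-quinic acid
Product: 8 1-O-caffeoylquinic acid, via N-caffeoylimidazole 5 (not isolated), via caffeic quinic mixed anhydride 6 (not isolated), via spiro orthoacid 7 (not isolated)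
Conditions: 4 (3 equiv), imidazole (0.5 equiv), 4 Å MS, DMF (0.3 M in 4), Ar, dark, 35 °C; 3 (1 equiv) added over 6 h, then 24 h; aq HCOOH to pH 2–3; C18 (H2O/MeOH, 0.1% HCOOH)
Reagents that add atoms: none
Why: Proposed new method: a carboxyl-relayed, imidazole-shuttled site-selective acylation in which imidazole takes the acyl group from 3 (classical nucleophilic catalysis of active-ester transfer) to give 5, which like other N-acylimidazoles ignores neutral alcohols and phenols at 35 °C but equilibrates with a carboxylic acid to the anhydride, so of the seven O–H groups present only the CO2H of 4 is acylated (6); in 6 the geminal tertiary 1-OH is the only hydroxyl that reaches the caffeoyl C=O through a five-membered (5-exo-trig) transition state (3-, 4- and 5-OH would need seven- or eight-membered ones), giving 7, which collapses by expelling carboxylate rather than alkoxide and so drains the uphill equilibria irreversibly into 8; attack at the quinic C=O is disfavoured as in a pivalic mixed anhydride (fully substituted α-carbon) and lactonisation by 5-OH needs chair inversion; only an acyl C–O bond is made, so C1, C3, C4, C5 and the E-alkene are retained; the closest known reaction types are the closing 1,4-O→O (Mumm-type) acyl transfer of the Passerini reaction onto a tertiary carbinol oxygen and anhydride formation from N-acylimidazoles and carboxylic acids.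

**Compound list**
1 | caffeic acid, (E)-3-(3,4-dihydroxyphenyl)prop-2-enoic acid | O=C(O)/C=C/c1ccc(O)c(O)c1 | starting material
2 | O-caffeoyl-N,N'-dicyclohexylisourea (E-caffeoyl on the isourea oxygen) | O=C(/C=C/c1ccc(O)c(O)c1)OC(=NC1CCCCC1)NC1CCCCC1 | intermediate
3 | N-succinimidyl (E)-caffeate, 2,5-dioxopyrrolidin-1-yl (E)-3-(3,4-dihydroxyphenyl)prop-2-enoate | O=C(/C=C/c1ccc(O)c(O)c1)ON1C(=O)CCC1=O | intermediate
4 | (−)-quinic acid, (1S,3R,4S,5R)-1,3,4,5-tetrahydroxycyclohexane-1-carboxylic acid | O[C@]1(C(=O)O)C[C@@H](O)[C@H](O)[C@H](O)C1 | starting material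
5 | N-caffeoylimidazole, (E)-3-(3,4-dihydroxyphenyl)-1-(imidazol-1-yl)prop-2-en-1-one | O=C(/C=C/c1ccc(O)c(O)c1)n1ccnc1 | intermediate
6 | caffeic quinic mixed anhydride: (E)-caffeoyl on the carboxyl oxygen of 4, all four ring OH free, ring configuration as in 4 | O=C(/C=C/c1ccc(O)c(O)c1)OC(=O)[C@@]1(O)C[C@@H](O)[C@H](O)[C@H](O)C1 | intermediate
7 | spiro orthoacid: 2-hydroxy-2-[(E)-2-(3,4-dihydroxyphenyl)ethenyl]-1,3-dioxolan-4-one whose C5 is C1 of the quinic ring (ring O1 = former 1-O); ring stereocentres as in 4, C2 undefined | OC1(/C=C/c2ccc(O)c(O)c2)OC(=O)[C@@]2(O1)C[C@@H](O)[C@H](O)[C@H](O)C2 | intermediate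
8 | 1-O-caffeoylquinic acid: (E)-caffeate ester of the tertiary 1-OH of 4, with CO2H, 3-OH, 4-OH and 5-OH free and configured as in 4 | O=C(/C=C/c1ccc(O)c(O)c1)O[C@]1(C(=O)O)C[C@@H](O)[C@H](O)[C@H](O)C1 | target

**Step count:** 2 steps in total. The longest linear sequence is 2 (1 → 3 → 8), and 4 enters in step 2.

**Most likely to fail.** The route has only two steps. Step 2 is therefore entered twice, once for each of its independent failure modes.

Risk 1 is step 2, the new relay acylation itself.
- Anhydride 6 may lactonise, with 5-OH attacking the quinic C=O to give quinide and caffeic acid.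
- Imidazole may attack the quinic carbonyl instead of the caffeoyl carbonyl.
- The shift onto the hindered O-1 may be too slow.
- The diagnostic for success is that none of H-3, H-4 and H-5 moves downfield to δ 5.0–5.4, while C-1 shifts downfield.

The fallback uses only known chemistry. It sets out from 4 and 1 and comes back at 8. Quinic acid 4 is heated with 2,2-dimethoxypropane and catalytic TsOH in acetone to give 3,4-O-isopropylidene-1,5-quinide F1, in which only the tertiary 1-OH is free. Caffeic acid 1 is acetylated (Ac2O, pyridine) to 3,4-di-O-acetylcaffeic acid F2. This is converted with oxalyl chloride and catalytic DMF into 3,4-di-O-acetylcaffeoyl chloride F3. DMAP/pyridine acylation of F1 with F3 in CH2Cl2 gives 1-O-(3,4-di-O-acetylcaffeoyl)-3,4-O-isopropylidene-1,5-quinide F4. Treatment with 1 M aq HCl/THF at rt for several days removes the acetonide and both acetates and opens the lactone, giving 8.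

Risk 2 is step 2, the free catechols. Phenolic O-acylation of 3, 5 or 8 could give depside oligomers faster than imidazole reverses them, or the catechol could oxidise during the long reaction. The fallback never uses an activated caffeic acid. It sets out from 4 and comes back at 8. 3,4-O-Isopropylidene-1,5-quinide F1, made as above, is heated with Meldrum's acid in toluene to give the 1-O-malonyl half-ester of the acetonide quinide F5. Knoevenagel–Doebner condensation of F5 with 3,4-dihydroxybenzaldehyde (pyridine, catalytic piperidine) builds the E-cinnamate and gives 1-O-caffeoyl-3,4-O-isopropylidene-1,5-quinide F6. Treatment with 1 M aq HCl/THF at rt then gives 8.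

Risk 3 is step 1. N-Acylurea formation or catechol acylation could erode the yield or purity of 3. The fallback abandons the active ester and the imidazole shuttle. It sets out from 1 and comes back at 6. Caffeic acid 1 is refluxed briefly in SOCl2 and stripped to give (E)-caffeoyl chloride F7. A THF solution of F7 is added at −20 °C to 4 (3 equiv) and Et3N (1 equiv) in DMF. The carboxylate is acylated in preference to the neutral hydroxyls, as in the first stage of a Yamaguchi mixed-anhydride protocol. This gives 6 directly, and 6 rearranges to 8 on warming.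

**Further compounds**
F1 | step 2 | 3,4-O-isopropylidene-1,5-quinide (γ-lactone CO2H/5-OH, acetonide on cis-3,4-diol, 1-OH free) | O[C@]1(C(=O)O2)C[C@@H]2[C@H](O3)[C@H](OC3(C)C)C1
F2 | step 2 | 3,4-di-O-acetylcaffeic acid (E) | CC(=O)Oc1ccc(/C=C/C(=O)O)cc1OC(C)=O
F3 | step 2 | 3,4-di-O-acetylcaffeoyl chloride (E) | CC(=O)Oc1ccc(/C=C/C(=O)Cl)cc1OC(C)=O
F4 | step 2 | 1-O-(3,4-di-O-acetylcaffeoyl)-3,4-O-isopropylidene-1,5-quinide | O=C(/C=C/c1ccc(OC(C)=O)c(OC(C)=O)c1)O[C@]1(C(=O)O2)C[C@@H]2[C@H](O3)[C@H](OC3(C)C)C1
F5 | step 2 | 1-O-malonyl half-ester of 3,4-O-isopropylidene-1,5-quinide | O=C(O)CC(=O)O[C@]1(C(=O)O2)C[C@@H]2[C@H](O3)[C@H](OC3(C)C)C1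
F6 | step 2 | 1-O-caffeoyl-3,4-O-isopropylidene-1,5-quinide (E) | O=C(/C=C/c1ccc(O)c(O)c1)O[C@]1(C(=O)O2)C[C@@H]2[C@H](O3)[C@H](OC3(C)C)C1
F7 | step 1 | (E)-caffeoyl chloride | O=C(Cl)/C=C/c1ccc(O)c(O)c1
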